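**Retrosynthetic overview**
1. Chrysomutanin ⇐ macrocyclic 10'-ketone 24, with C10' set last by a reagent-controlled Corey–Bakshi–Shibata reduction.
2. 24 ⇐ open-chain bromo ketone 22: the 14-membered ring is closed at C8'–C9' by intramolecular SN2 allylation of a methyl-ketone enolate (no π-allyl metal, so both Z olefins are kept).
3. 22 ⇐ phenol 19 + 3-bromo-3-methylbutan-2-one: tertiary aryl ether at the free 6-OH (the 8-OH is chelated by the lactone C=O).
4. 19 ⇐ constitutionally symmetric dibromide 13: one Br gives the aryl–allyl bond to the Z,Z-chloride 7 (nerol + Still–Gennari), the other gives the δ-lactone by Pd carbonylation; C3 comes from (R)-propylene oxide.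
5. Ring order: arene (purchased) → δ-lactone ring (step 9) → 14-membered ring (step 13).

Assumption: the SMILES is read as 3R, 10'S with both ring olefins Z (C1'/C4' cis and C5'/C8' cis, a nerol-type chain); primes number the terpenoid chain from the aryl-bound CH2 (C1') to the ether carbon (C11').

**Step 1**
Reactants: 1 nerol
Product: 2 neryl chloride
Conditions: PPh3, CCl4, reflux
Reagents that add atoms: carbon tetrachloride, ClC(Cl)(Cl)Cl
Why: Appel chlorination converts the primary allylic alcohol by SN2 without allylic transposition or loss of the Z geometry, as in the standard preparation of geranyl chloride.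

**Step 2**
Reactants: 2 neryl chloride
Product: 4 (4Z)-6-chloro-4-methylhex-4-enal, via ozonide 3 (not isolated)
Conditions: O3 (1 equiv, Sudan Red 7B end point), CH2Cl2, −78 °C; then Me2S, −78 °C → rt
Reagents that add atoms: ozone, [O-][O+]=O
Why: Chemoselective ozonolysis cleaves only the electron-rich isopropylidene olefin, because the 2,3-olefin is deactivated by the allylic chlorine, and reductive work-up of the ozonide gives the aldehyde.

**Step 3**
Reactants: 4 (4Z)-6-chloro-4-methylhex-4-enal, 5 ethyl 2-[bis(2,2,2-trifluoroethoxy)phosphoryl]propanoate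
Product: 7 ethyl (2Z,6Z)-8-chloro-2,6-dimethylocta-2,6-dienoate, via potassium phosphonate carbanion 6 (not isolated)
Conditions: 5, KN(SiMe3)2, 18-crown-6, THF, −78 °C; then 4, −78 °C
Reagents that add atoms: none
Why: Still–Gennari olefination (trifluoroethyl phosphonate, dissociated potassium ion) gives the Z 2-methyl enoate under kinetic control (typically >10:1), which sets the future C6'=C7' geometry.

**Step 4**
Reactants: 8 5-bromobenzene-1,3-diol
Product: 9 1-bromo-3,5-bis(methoxymethoxy)benzene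
Conditions: MOMCl (2.4 equiv), i-Pr2NEt, CH2Cl2, 0 °C → rt
Reagents that add atoms: chloromethyl methyl ether, COCCl
Why: Standard phenol acetalisation; the MOM ethers survive the organometallic steps and are later removed without touching the olefins.

**Step 5**
Reactants: 9 1-bromo-3,5-bis(methoxymethoxy)benzene, 10 (R)-2-methyloxirane
Product: 12 (2R)-1-[3,5-bis(methoxymethoxy)phenyl]propan-2-ol, via aryl Grignard reagent 11 (not isolated)
Conditions: Mg, THF, 40 °C; then CuI (10 mol %), 10, −30 → 0 °C; H2O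
Reagents that add atoms: none
Why: Copper-catalysed epoxide opening by the aryl Grignard reagent occurs at the unsubstituted carbon, so the stereocentre of (R)-propylene oxide is carried over unchanged as the R carbinol (future C3).

**Step 6**
Reactants: 12 (2R)-1-[3,5-bis(methoxymethoxy)phenyl]propan-2-ol
Product: 13 (2R)-1-[2,6-dibromo-3,5-bis(methoxymethoxy)phenyl]propan-2-ol
Conditions: NBS (2.1 equiv), MeCN, 0 °C → rt
Reagents that add atoms: N-bromosuccinimide, BrN1C(=O)CCC1=O
Why: Electrophilic aromatic bromination goes para to each OMOM group (positions 2 and 6) rather than to the doubly ortho position 4, giving a dibromide whose two bromines are constitutionally equivalent.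

**Step 7**
Reactants: 13 (2R)-1-[2,6-dibromo-3,5-bis(methoxymethoxy)phenyl]propan-2-ol, 7 ethyl (2Z,6Z)-8-chloro-2,6-dimethylocta-2,6-dienoate
Product: 16 ethyl (2Z,6Z)-8-{3-bromo-2-[(2R)-2-hydroxypropyl]-4,6-bis(methoxymethoxy)phenyl}-2,6-dimethylocta-2,6-dienoate, via aryllithium alkoxide 14 (not isolated), via arylmagnesium bromide 15 (not isolated)
Conditions: n-BuLi (2.05 equiv), THF, −78 °C; MgBr2·OEt2, −78 → −20 °C; CuI (10 mol %), 7 (1.2 equiv), −20 → 0 °C
Reagents that add atoms: none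
Why: After alkoxide formation a single Br/Li exchange, transmetalation to magnesium and Kochi-type copper-catalysed SN2 allylic substitution at the primary carbon of the γ,γ-disubstituted allyl chloride join the fragments; no π-allyl metal species is formed, so both Z olefins are retained, and the α-methyl-β-alkyl enoate is a poor acceptor.

**Step 8**
Reactants: 16 ethyl (2Z,6Z)-8-{3-bromo-2-[(2R)-2-hydroxypropyl]-4,6-bis(methoxymethoxy)phenyl}-2,6-dimethylocta-2,6-dienoate
Product: 17 (2Z,6Z)-8-{3-bromo-2-[(2R)-2-hydroxypropyl]-4,6-bis(methoxymethoxy)phenyl}-2,6-dimethylocta-2,6-dien-1-ol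
Conditions: i-Bu2AlH (3.5 equiv), CH2Cl2, −78 °C; aq. potassium sodium tartrate
Reagents that add atoms: none
Why: 1,2-Reduction of the unsaturated ester by the aluminium hydride gives the Z allylic alcohol with the geometry unchanged, while the aryl bromide and MOM ethers are inert.

**Step 9**
Reactants: 17 (2Z,6Z)-8-{3-bromo-2-[(2R)-2-hydroxypropyl]-4,6-bis(methoxymethoxy)phenyl}-2,6-dimethylocta-2,6-dien-1-ol
Product: 18 (3R)-5-[(2Z,6Z)-8-hydroxy-3,7-dimethylocta-2,6-dien-1-yl]-6,8-bis(methoxymethoxy)-3-methyl-3,4-dihydro-1H-isochromen-1-one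
Conditions: Pd(OAc)2 (5 mol %), Xantphos (6 mol %), CO (1 atm), Et3N, toluene (0.02 M), 90 °C
Reagents that add atoms: carbon monoxide, [C-]#[O+]
Why: Palladium-catalysed carbonylative lactonisation (oxidative addition of the aryl bromide to zerovalent palladium, CO insertion, intramolecular capture of the acyl-palladium) forms the δ-lactone, because only the secondary alcohol can close a six-membered ring.

**Step 10**
Reactants: 18 (3R)-5-[(2Z,6Z)-8-hydroxy-3,7-dimethylocta-2,6-dien-1-yl]-6,8-bis(methoxymethoxy)-3-methyl-3,4-dihydro-1H-isochromen-1-one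
Product: 19 (3R)-6,8-dihydroxy-5-[(2Z,6Z)-8-hydroxy-3,7-dimethylocta-2,6-dien-1-yl]-3-methyl-3,4-dihydro-1H-isochromen-1-one
Conditions: HCl (1 M in MeOH), THF, 0 °C → rt
Reagents that add atoms: none
Why: Acid-catalysed acetal exchange with methanol removes both aryl MOM ethers under conditions that the tiglyl-type primary allylic alcohol and the trisubstituted olefins tolerate.

**Step 11**
Reactants: 19 (3R)-6,8-dihydroxy-5-[(2Z,6Z)-8-hydroxy-3,7-dimethylocta-2,6-dien-1-yl]-3-methyl-3,4-dihydro-1H-isochromen-1-one, 20 3-bromo-3-methylbutan-2-one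
Product: 21 (3R)-8-hydroxy-5-[(2Z,6Z)-8-hydroxy-3,7-dimethylocta-2,6-dien-1-yl]-3-methyl-6-[(2-methyl-3-oxobutan-2-yl)oxy]-3,4-dihydro-1H-isochromen-1-one
Conditions: 20 (3 equiv), K2CO3, DMF, 50 °C
Reagents that add atoms: none
Why: Williamson-type O-alkylation by a tertiary α-bromo ketone (the fibrate-type etherification) occurs at the acidic, non-chelated 6-OH para to the carbonyl, while the hydrogen-bonded 8-OH and the aliphatic OH do not react under carbonate conditions.

**Step 12**
Reactants: 21 (3R)-8-hydroxy-5-[(2Z,6Z)-8-hydroxy-3,7-dimethylocta-2,6-dien-1-yl]-3-methyl-6-[(2-methyl-3-oxobutan-2-yl)oxy]-3,4-dihydro-1H-isochromen-1-one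
Product: 22 (3R)-5-[(2Z,6Z)-8-bromo-3,7-dimethylocta-2,6-dien-1-yl]-8-hydroxy-3-methyl-6-[(2-methyl-3-oxobutan-2-yl)oxy]-3,4-dihydro-1H-isochromen-1-one
Conditions: CBr4 (1.2 equiv), PPh3 (1.2 equiv), CH2Cl2, 0 °C; used at once
Reagents that add atoms: carbon tetrabromide, BrC(Br)(Br)Br
Why: Appel bromination converts only the primary allylic alcohol, by SN2 without transposition or Z→E change, and leaves the chelated phenol and the ketone untouched at 0 °C.

**Step 13**
Reactants: 22 (3R)-5-[(2Z,6Z)-8-bromo-3,7-dimethylocta-2,6-dien-1-yl]-8-hydroxy-3-methyl-6-[(2-methyl-3-oxobutan-2-yl)oxy]-3,4-dihydro-1H-isochromen-1-one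
Product: 24 macrocyclic 10'-ketone (10'-dehydrochrysomutanin), via dilithium phenoxide-enolate 23 (not isolated)
Conditions: LiN(SiMe3)2 (2.5 equiv), THF/DMPU 10:1, 2 mM, syringe-pump addition of 22 at −78 °C, then → 0 °C
Reagents that add atoms: none
Why: Proposed new method: intramolecular SN2 C-allylation of a kinetically formed lithium methyl-ketone enolate under high dilution closes the 14-membered ring, helped by the single enolisable position, the poor nucleophilicity of the chelated lithium 8-phenoxide and the pre-bent chain (two cis olefins, ortho-disubstituted arene); the closest known reactions are macrocyclic alkylations of allylic halides by stabilised carbanions (malonates, β-keto esters, protected cyanohydrins) and ordinary intermolecular enolate allylations.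

**Step 14**
Reactants: 24 macrocyclic 10'-ketone (10'-dehydrochrysomutanin)
Product: 25 chrysomutanin
Conditions: (R)-2-methyl-CBS-oxazaborolidine (1 equiv), catecholborane (3 equiv), toluene, −78 → −30 °C; MeOH, pH 7 buffer
Reagents that add atoms: none
Why: Corey–Bakshi–Shibata reduction with the R catalyst delivers hydride to the face that gives the 10'S carbinol (large group C(CH3)2OAr versus small CH2, the mirror image of the S-catalyst/pinacolone → R outcome), and catecholborane at low temperature spares the trisubstituted olefins and the lactone.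

**Compound list**
1 | nerol, (2Z)-3,7-dimethylocta-2,6-dien-1-ol | CC(C)=CCC/C(C)=C\CO | starting material
2 | neryl chloride, (2Z)-1-chloro-3,7-dimethylocta-2,6-diene | CC(C)=CCC/C(C)=C\CCl | intermediate
3 | 3-[(3Z)-5-chloro-3-methylpent-3-en-1-yl]-5,5-dimethyl-1,2,4-trioxolane (ozonide of 2) | CC1(C)OOC(CC/C(C)=C\CCl)O1 | intermediate
4 | (4Z)-6-chloro-4-methylhex-4-enal | O=CCC/C(C)=C\CCl | intermediate
5 | ethyl 2-[bis(2,2,2-trifluoroethoxy)phosphoryl]propanoate | CCOC(=O)C(C)P(=O)(OCC(F)(F)F)OCC(F)(F)F | starting material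
6 | potassium salt of the α-carbanion of 5 | CCOC(=O)[C-](C)P(=O)(OCC(F)(F)F)OCC(F)(F)F.[K+] | intermediate
7 | ethyl (2Z,6Z)-8-chloro-2,6-dimethylocta-2,6-dienoate | CCOC(=O)/C(C)=C\CC/C(C)=C\CCl | intermediate
8 | 5-bromobenzene-1,3-diol | Oc1cc(O)cc(Br)c1 | starting material
9 | 1-bromo-3,5-bis(methoxymethoxy)benzene | COCOc1cc(Br)cc(OCOC)c1 | intermediate
10 | (R)-2-methyloxirane, (R)-propylene oxide | C[C@@H]1CO1 | starting material
11 | [3,5-bis(methoxymethoxy)phenyl]magnesium bromide | COCOc1cc([Mg]Br)cc(OCOC)c1 | intermediate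
12 | (2R)-1-[3,5-bis(methoxymethoxy)phenyl]propan-2-ol | C[C@@H](O)Cc1cc(OCOC)cc(OCOC)c1 | intermediate
13 | (2R)-1-[2,6-dibromo-3,5-bis(methoxymethoxy)phenyl]propan-2-ol | C[C@@H](O)Cc1c(Br)c(OCOC)cc(OCOC)c1Br | intermediate
14 | lithium (2R)-1-[2-bromo-6-lithio-3,5-bis(methoxymethoxy)phenyl]propan-2-olate | C[C@@H](O[Li])Cc1c(Br)c(OCOC)cc(OCOC)c1[Li] | intermediate
15 | {3-bromo-2-[(2R)-2-(lithiooxy)propyl]-4,6-bis(methoxymethoxy)phenyl}magnesium bromide | C[C@@H](O[Li])Cc1c(Br)c(OCOC)cc(OCOC)c1[Mg]Br | intermediate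
16 | ethyl (2Z,6Z)-8-{3-bromo-2-[(2R)-2-hydroxypropyl]-4,6-bis(methoxymethoxy)phenyl}-2,6-dimethylocta-2,6-dienoate | C[C@@H](O)Cc1c(Br)c(OCOC)cc(OCOC)c1C/C=C(C)\CC/C=C(C)\C(=O)OCC | intermediate
17 | (2Z,6Z)-8-{3-bromo-2-[(2R)-2-hydroxypropyl]-4,6-bis(methoxymethoxy)phenyl}-2,6-dimethylocta-2,6-dien-1-ol | C[C@@H](O)Cc1c(Br)c(OCOC)cc(OCOC)c1C/C=C(C)\CC/C=C(C)\CO | intermediate
18 | (3R)-5-[(2Z,6Z)-8-hydroxy-3,7-dimethylocta-2,6-dien-1-yl]-6,8-bis(methoxymethoxy)-3-methyl-3,4-dihydro-1H-isochromen-1-one | C[C@@H]1Cc2c(C/C=C(C)\CC/C=C(C)\CO)c(OCOC)cc(OCOC)c2C(=O)O1 | intermediate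
19 | (3R)-6,8-dihydroxy-5-[(2Z,6Z)-8-hydroxy-3,7-dimethylocta-2,6-dien-1-yl]-3-methyl-3,4-dihydro-1H-isochromen-1-one | C[C@@H]1Cc2c(C/C=C(C)\CC/C=C(C)\CO)c(O)cc(O)c2C(=O)O1 | intermediate
20 | 3-bromo-3-methylbutan-2-one | CC(=O)C(C)(C)Br | starting material
21 | (3R)-8-hydroxy-5-[(2Z,6Z)-8-hydroxy-3,7-dimethylocta-2,6-dien-1-yl]-3-methyl-6-[(2-methyl-3-oxobutan-2-yl)oxy]-3,4-dihydro-1H-isochromen-1-one | C[C@@H]1Cc2c(C/C=C(C)\CC/C=C(C)\CO)c(OC(C)(C)C(C)=O)cc(O)c2C(=O)O1 | intermediate
22 | (3R)-5-[(2Z,6Z)-8-bromo-3,7-dimethylocta-2,6-dien-1-yl]-8-hydroxy-3-methyl-6-[(2-methyl-3-oxobutan-2-yl)oxy]-3,4-dihydro-1H-isochromen-1-one | C[C@@H]1Cc2c(C/C=C(C)\CC/C=C(C)\CBr)c(OC(C)(C)C(C)=O)cc(O)c2C(=O)O1 | intermediate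
23 | dilithium 8-phenoxide / C9'-C10' enolate of 22 | C[C@@H]1Cc2c(C/C=C(C)\CC/C=C(C)\CBr)c(OC(C)(C)C(=C)O[Li])cc(O[Li])c2C(=O)O1 | intermediate
24 | macrocyclic 10'-ketone (10'-dehydrochrysomutanin): 3R, both ring olefins Z, 14-membered ring through C5–C1' and O6–C11', C=O at C10' | C/C1=C/Cc2c(cc(O)c3c2C[C@@H](C)OC3=O)OC(C)(C)C(=O)CC/C(C)=C\CC1 | intermediate
25 | chrysomutanin (3R, 10'S, 2'Z, 6'Z) | C/C1=C/Cc2c(cc(O)c3c2C[C@@H](C)OC3=O)OC(C)(C)[C@@H](O)CC/C(C)=C\CC1 | target

**Step count and risk**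
Total steps: 14 (steps 1–3 make fragment 7; steps 4–14 carry the arene).
Longest linear sequence: 11 steps (8 → 25, steps 4–14; the nerol branch, steps 1–3 then 7–14, is also 11).

Three steps most likely to fail:

Step 13 (macrocyclic enolate allylation; risks are oligomerisation, O-alkylation, or loss of the α'-aryloxide). The fallback sets out from 19 and comes back at 24, and replaces the simple enolate by a doubly stabilised carbanion. Phenol 19 is alkylated at 6-OH (K2CO3, acetone) with methyl 4-bromo-4-methyl-3-oxopentanoate F1 (made from commercial methyl 4-methyl-3-oxopentanoate and Br2) to give the β-keto ester ether, methyl 4-{[(3R)-8-hydroxy-5-[(2Z,6Z)-8-hydroxy-3,7-dimethylocta-2,6-dien-1-yl]-3-methyl-1-oxo-3,4-dihydro-1H-isochromen-6-yl]oxy}-4-methyl-3-oxopentanoate F2. Appel bromination (CBr4, PPh3) gives the corresponding allylic bromide F3. Cs2CO3 in MeCN at 1 mM then closes the ring by soft C-alkylation (the established malonate/β-keto ester macro-alkylation of allylic halides) to the macrocyclic β-keto ester F4 (C9' epimers). Krapcho demethoxycarbonylation (LiCl, wet DMSO, 120 °C) gives ketone 24.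

Step 11 (tertiary ether at a hindered, weakly nucleophilic phenol; risks are elimination of 20 and oxa-Michael addition). The fallback sets out from 19 and comes back at 21, and builds the C–O bond by copper-catalysed propargylic substitution instead. 19 with 3-chloro-3-methylbut-1-yne, CuCl2·2H2O (cat.) and DBU in MeCN at 0 °C gives the 1,1-dimethylpropargyl ether, (3R)-8-hydroxy-5-[(2Z,6Z)-8-hydroxy-3,7-dimethylocta-2,6-dien-1-yl]-3-methyl-6-[(2-methylbut-3-yn-2-yl)oxy]-3,4-dihydro-1H-isochromen-1-one F5. Markovnikov hydration of the terminal alkyne with (IPr)AuCl/AgSbF6 (cat., IPr = 1,3-bis(2,6-diisopropylphenyl)imidazol-2-ylidene) in dioxane/H2O then gives methyl ketone 21; the aqueous medium is chosen to favour hydration over chromene formation at C7.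

Step 7 (selective mono Br/Li exchange and aryl–allyl coupling in the presence of an enoate). The fallback sets out from 13 and 7 and comes back at 18, and forms the lactone before the chain is attached. Carbonylative lactonisation of 13 (Pd(OAc)2, Xantphos, CO, Et3N; only one bromine can lactonise) gives (3R)-5-bromo-6,8-bis(methoxymethoxy)-3-methyl-3,4-dihydro-1H-isochromen-1-one F6. Separately, 7 is reduced with i-Bu2AlH to (2Z,6Z)-8-chloro-2,6-dimethylocta-2,6-dien-1-ol F7 and silylated (TBSCl, imidazole) to its tert-butyldimethylsilyl ether F8. Br/Mg exchange on F6 with i-PrBu2MgLi at −78 °C (the 2,6-disubstituted lactone carbonyl is shielded), then CuI-catalysed coupling with F8, gives the silyl ether of 18, (3R)-5-[(2Z,6Z)-8-(tert-butyldimethylsilyloxy)-3,7-dimethylocta-2,6-dien-1-yl]-6,8-bis(methoxymethoxy)-3-methyl-3,4-dihydro-1H-isochromen-1-one F9. Bu4NF then gives 18.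

**Further compounds**
F1 | step 13 | methyl 4-bromo-4-methyl-3-oxopentanoate | COC(=O)CC(=O)C(C)(C)Br
F2 | step 13 | methyl 4-{[(3R)-8-hydroxy-5-[(2Z,6Z)-8-hydroxy-3,7-dimethylocta-2,6-dien-1-yl]-3-methyl-1-oxo-3,4-dihydro-1H-isochromen-6-yl]oxy}-4-methyl-3-oxopentanoate | C[C@@H]1Cc2c(C/C=C(C)\CC/C=C(C)\CO)c(OC(C)(C)C(=O)CC(=O)OC)cc(O)c2C(=O)O1
F3 | step 13 | methyl 4-{[(3R)-5-[(2Z,6Z)-8-bromo-3,7-dimethylocta-2,6-dien-1-yl]-8-hydroxy-3-methyl-1-oxo-3,4-dihydro-1H-isochromen-6-yl]oxy}-4-methyl-3-oxopentanoate | C[C@@H]1Cc2c(C/C=C(C)\CC/C=C(C)\CBr)c(OC(C)(C)C(=O)CC(=O)OC)cc(O)c2C(=O)O1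
F4 | step 13 | macrocyclic β-keto ester: 24 bearing CO2CH3 at C9' (C9' epimers) | C/C1=C/Cc2c(cc(O)c3c2C[C@@H](C)OC3=O)OC(C)(C)C(=O)C(C(=O)OC)C/C(C)=C\CC1
F5 | step 11 | (3R)-8-hydroxy-5-[(2Z,6Z)-8-hydroxy-3,7-dimethylocta-2,6-dien-1-yl]-3-methyl-6-[(2-methylbut-3-yn-2-yl)oxy]-3,4-dihydro-1H-isochromen-1-one | C[C@@H]1Cc2c(C/C=C(C)\CC/C=C(C)\CO)c(OC(C)(C)C#C)cc(O)c2C(=O)O1
F6 | step 7 | (3R)-5-bromo-6,8-bis(methoxymethoxy)-3-methyl-3,4-dihydro-1H-isochromen-1-one | C[C@@H]1Cc2c(Br)c(OCOC)cc(OCOC)c2C(=O)O1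
F7 | step 7 | (2Z,6Z)-8-chloro-2,6-dimethylocta-2,6-dien-1-ol | OC/C(C)=C\CC/C(C)=C\CCl
F8 | step 7 | tert-butyl{[(2Z,6Z)-8-chloro-2,6-dimethylocta-2,6-dien-1-yl]oxy}dimethylsilane | CC(C)(C)[Si](C)(C)OC/C(C)=C\CC/C(C)=C\CCl
F9 | step 7 | (3R)-5-[(2Z,6Z)-8-(tert-butyldimethylsilyloxy)-3,7-dimethylocta-2,6-dien-1-yl]-6,8-bis(methoxymethoxy)-3-methyl-3,4-dihydro-1H-isochromen-1-one | C[C@@H]1Cc2c(C/C=C(C)\CC/C=C(C)\CO[Si](C)(C)C(C)(C)C)c(OCOC)cc(OCOC)c2C(=O)O1
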